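Compound numbers are those of the forward steps; the full list with SMILES follows step 14.

## Analysis of the target

Gnetucleistol F (19) is a stilbenolignan built on a 2,3-dihydrobenzofuran: the benzo ring (ring A, C3a to C7a) carries a methoxy group at C7 and, at C5, an (E)-styryl arm ending in a resorcinol ring (ring C), while C2 carries a syringyl ring (ring B, 4-hydroxy-3,5-dimethoxyphenyl) and C3 a hydroxymethyl group. The only stereocentres are the neighbouring C2 (R) and C3 (S); aryl and hydroxymethyl are trans, which is also the more stable arrangement on this ring. The two centres differ in character: C2 is a benzylic ether carbon on an aryl ring with a para oxygen, so the C2–O1 bond can ionise under acid (or open to a para-quinone methide under base once the ring B phenol is free) and close again, whereas C3 keeps its configuration once made. The absolute configuration therefore has to be fixed at C3, and C2 can be left to relax to trans. The sensitive groups are the three phenols, the electron-rich (E)-stilbene (air, light, strong acid) and the labile C2–O1 bond. The synthesis is hard for two reasons: three differently oxygenated arenes must be joined, so a biomimetic oxidative coupling cannot be selective, and the ring offers no neighbouring group to direct a reagent other than the ring A oxygen itself. The plan reads C2–C3 as a former double bond: the hydroxymethyl carbon on C3 and O1 on C2 are a carbon electrophile and an internal oxygen nucleophile added across the C2=C3 bond of an (E)-2-hydroxystilbene linking ring A to ring B.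

## Retrosynthetic reasoning

**19 ⇒ 18 (four O–Si bonds).** All four hydroxyl groups are carried as silyl ethers and released together. The free phenols and the oxidation-prone hydroxystilbene then exist only after the last step.

**18 ⇒ 12 + 17 (the C=C bond of the styryl arm).** This is the one C–C bond outside the stereogenic core that splits the molecule into two pieces of useful size. Making it late keeps a second electron-rich alkene away from the acid and formaldehyde of the key step. The forward olefination has to give the E isomer and must not open the base-sensitive dihydrofuran of aldehyde 12. A Heck union at a C5 halide would shorten the end, but a halide would not give ring A the deactivation that the ester supplies in the key step.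

**12 ⇒ 11 ⇒ 10 ⇒ 9 (oxidation level at C5, protection of the primary alcohol).** The C5 carbon is carried through the key step as a methyl ester, which is inert to acid and formaldehyde. Afterwards the primary alcohol of 9 is silylated (10), the ester is reduced (11) and the benzylic alcohol is re-oxidised (12).

**9 ⇒ 6 + 7 (C3–CH2OH and C2–O1, cut together).** This double cut removes both stereocentres and the heterocycle at once and leads to a flat, achiral stilbene 6 and formaldehyde 7. Cutting only one ring bond (C2–O1, O1–C7a or C3–C3a) would leave one or two stereocentres to be built in an open chain. The forward reaction must add the carbon electrophile at C3 and not at C2, choose one face of the alkene at C3 through a chiral acid, and close the ring trans. The ester of 6 sits para to the ring A hydroxyl and meta to the alkene; it ties up the oxygen lone pair and makes positive charge next to ring A less favourable.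

**6 ⇒ 5 + 3 (aryl–vinyl bond on the ring A side).** The halide is placed on ring A because iodide 5 comes in one step from methyl vanillate 4: the hydroxyl directs iodination to its only free ortho position. Styrene 3 comes from syringaldehyde 1 through silyl ether 2. The forward Heck coupling must be E-selective and tolerate the free phenol of 5.

**17 ⇒ 16 ⇒ 15 ⇒ 14 ⇒ 13 (C–P, C–Br, C–H, O–Si).** The phosphonate is reached from 3,5-dihydroxybenzaldehyde 13 by silylation, reduction, bromination and an Arbuzov reaction. Bulky silyl groups are chosen so that the aryl ethers survive the base of the olefination.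

## Alternatives that were turned down

Alternative 1: The aryl ether bond O1–C7a is cut. The precursor is the open-chain bromo alcohol A2, in which both stereocentres already exist. CuI with a phenanthroline ligand and Cs2CO3 would couple the secondary benzylic alkoxide with the ortho bromide and give dihydrobenzofuran A1. Both centres are retained, because the new bond forms at an arene carbon.
- For: no cation appears at C2 during ring closure, so the product has exactly the configuration that was built in. Intramolecular copper-mediated C–O coupling is an established reaction type, and on this point it is stronger than the chosen plan.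
- Against: A2 needs two stereocentres with correct relative and absolute configuration, where the chosen plan has to control only C3. The bromide is flanked by a methoxy group and the branched chain, which makes it a hindered coupling partner. A1 has no substituent at C5, so the carbon for the styryl arm would have to be introduced later by electrophilic substitution on a molecule with two competing electron-rich rings. The methoxymethyl group needs a separate acidic deprotection.
- Comparison: the route would be longer (an aldol sequence to A2, ring closure, C5 functionalisation, olefination, two deprotections), with its risk spread over several steps. The chosen plan makes the ring and both centres in one catalytic step from a flat precursor that already carries the C5 handle.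

Alternative 2: The C3–C3a bond is traced back to a ring contraction. The enantioenriched flavanone A4 would be treated with PhI(OAc)2 and acid in trimethyl orthoformate. The enol ether is attacked at C3 by the iodine electrophile, the ring A carbon shifts from the former carbonyl carbon to C3 as iodobenzene leaves, and the carbonyl carbon ends as the methyl ester of the trans product A3.
- For: oxidative ring contraction of flavanones is a known reaction type and gives the trans isomer directly. The C5 bromide of A3 allows the styryl arm to be attached by a direct Heck coupling, so the end of the route is shorter than in the chosen plan.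
- Against: the stereochemistry rests on the flavanone C2 centre, which is benzylic, next to oxygen and beta to the carbonyl group. It can racemise by ring opening to the chalcone under the acidic conditions of enol ether formation. The contraction competes with migration of ring B (towards an isoflavone) and with dehydrogenation; an oxygen-rich ring B is a good migrating group, and the pivalate only partly damps this. The flavanone needs its own asymmetric synthesis, and the C3 ester must then be reduced to the alcohol.
- Comparison: the chosen plan fixes the absolute configuration at C3, which cannot epimerise, has no competing migration, and delivers the hydroxymethyl group at the right oxidation level.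

Alternative 3: Only the C2–O1 bond is cut. Acid would ionise the benzylic carbinol of diol A6, as either carbinol epimer, and the ortho phenol of ring A would add to C2 and give the trans dihydrobenzofuran A5.
- For: this is the most dependable closure for this ring system. It is stereoconvergent at C2, tolerates free phenols, needs no new method, and the C5 bromide again allows a Heck end-game. On certainty it is stronger than the chosen plan.
- Against: the whole stereochemical burden moves to C2 of an open-chain 2-arylpropane-1,3-diol. That centre would have to be set with a stoichiometric auxiliary (acylation, aldol, reductive cleavage) together with protection and release of the ring A phenol. The aldol also creates a carbinol centre that is then discarded.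
- Comparison: the chosen plan uses the same closing event (phenol capture of a ring-B-stabilised cation at C2) but merges it with the C–C bond formation, replaces the auxiliary by a catalyst and saves several steps. The logic of Alternative 3 is kept as the fallback for the key step.

Key step: step 5

Assumption: formaldehyde 7 is supplied as paraformaldehyde. The antipode of the chiral acid that leads to 3S is chosen in a pilot run, because its sense of induction on a 1,2-diaryl alkene cannot be derived from terminal styrenes.

## Route

Step 1
Reactants: 1 syringaldehyde (4-hydroxy-3,5-dimethoxybenzaldehyde)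
Product: 2 3,5-dimethoxy-4-(triisopropylsilyloxy)benzaldehyde
Conditions: i-Pr3SiCl, imidazole, DMAP (cat.), DMF, rt to 40 °C
Reagents that add atoms: triisopropylsilyl chloride, CC(C)[Si](Cl)(C(C)C)C(C)C
Why: Standard silylation of a phenol; the hindered triisopropylsilyl ether between two methoxy groups should survive the basic, acidic and hydride steps up to step 14.

Step 2
Reactants: 2 3,5-dimethoxy-4-(triisopropylsilyloxy)benzaldehyde
Product: 3 3,5-dimethoxy-4-(triisopropylsilyloxy)styrene
Conditions: Ph3PCH3Br, NaN(SiMe3)2, THF, 0 °C to rt
Reagents that add atoms: methyltriphenylphosphonium bromide, C[P+](c1ccccc1)(c1ccccc1)c1ccccc1.[Br-]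
Why: Wittig methylenation of an aromatic aldehyde; the non-nucleophilic amide base leaves the aryl silyl ether alone.

Step 3
Reactants: 4 methyl vanillate (methyl 4-hydroxy-3-methoxybenzoate)
Product: 5 methyl 4-hydroxy-3-iodo-5-methoxybenzoate
Conditions: N-iodosuccinimide, CF3CO2H (cat.), MeCN, rt
Reagents that add atoms: N-iodosuccinimide, O=C1CCC(=O)N1I
Why: Electrophilic aromatic iodination; the hydroxyl group directs to its only free ortho position, the para position being taken by the ester.

Step 4
Reactants: 5 methyl 4-hydroxy-3-iodo-5-methoxybenzoate; 3 3,5-dimethoxy-4-(triisopropylsilyloxy)styrene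
Product: 6 methyl 4-hydroxy-3-methoxy-5-[(E)-2-[3,5-dimethoxy-4-(triisopropylsilyloxy)phenyl]vinyl]benzoate
Conditions: Pd(OAc)2 (5 mol%), P(o-tol)3, Et3N, DMF, 90 °C
Reagents that add atoms: none
Why: Mizoroki–Heck reaction: zerovalent palladium inserts into the C–I bond (activated by the para ester), the styrene inserts with the aryl group going to its terminal carbon, and syn beta-hydride elimination gives the (E)-stilbene; ortho-iodophenols are known to couple without protection and the amine base does not disturb the silyl ether.

Step 5
Reactants: 6 methyl 4-hydroxy-3-methoxy-5-[(E)-2-[3,5-dimethoxy-4-(triisopropylsilyloxy)phenyl]vinyl]benzoate; 7 formaldehyde (as paraformaldehyde)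
Product: 9 methyl (2R,3S)-2-[3,5-dimethoxy-4-(triisopropylsilyloxy)phenyl]-3-(hydroxymethyl)-7-methoxy-2,3-dihydrobenzofuran-5-carboxylate, via open-chain benzylic cation 8 (not isolated)
Conditions: (CH2O)n (1.5 equiv), chiral BINOL-derived imidodiphosphorimidate acid (5 mol%), CHCl3, 0 °C to rt; then MeOH, aq. NaHCO3
Reagents that add atoms: none
Why: Proposed new method: the acid depolymerises paraformaldehyde and holds a protonated formaldehyde unit in the pocket of its chiral anion; the alkene of 6 attacks it through C3, the carbon on ring A, which forms the C3–CH2OH bond and leaves the charge on C2 as cation 8, a quinone-methide-like oxocarbenium ion carried by the para-silyloxy ring B, and the ortho hydroxyl of ring A then adds to C2. The closest known reaction types are the enantioselective intermolecular Prins reaction of styrenes with paraformaldehyde under imidodiphosphorimidate catalysis, where the cation is taken up by a second formaldehyde to give 1,3-dioxanes, and the cyclisation of 2-hydroxystilbenes induced by selenium or halogen electrophiles to trans-3-substituted 2-aryl-2,3-dihydrobenzofurans; what is new is a carbon electrophile on a 1,2-diaryl alkene combined with internal phenol capture. The dihydrofuran closes by 5-exo-trig attack of O1 on the exocyclic C2=C1' bond of the quinone-methide form of 8 (counted from the original alkene the same bond formation is 5-endo, which is why it needs the cationic, stepwise or strongly asynchronous pathway). C3 is controlled by the catalyst: the chiral counteranion decides which face of the planar stilbene meets formaldehyde, and the antipode that gives 3S is used. C2 is controlled by the substrate: O1 adds to the flat cation on the side away from the new hydroxymethyl group to give the trans (2R) isomer, and since C2–O1 can ionise again under the acid, any cis isomer should drain to trans without affecting C3. The selectivity the step needs most is regioselectivity for bond formation at C3, and 6 secures it in three ways: only a cation on C2 lies within reach of the phenol oxygen, the ester para to that hydroxyl (meta to the alkene) lowers the ability of ring A to carry charge at its benzylic carbon, and the silyloxy group is para to C2. Ring A itself cannot be hydroxymethylated because both ortho positions and the para position of its hydroxyl are substituted, and a small excess of formaldehyde keeps capture by a second aldehyde (dioxane formation) behind the faster internal closure. A methanolic bicarbonate work-up cleaves any hemiformal on the new primary alcohol.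

Step 6
Reactants: 9 methyl (2R,3S)-2-[3,5-dimethoxy-4-(triisopropylsilyloxy)phenyl]-3-(hydroxymethyl)-7-methoxy-2,3-dihydrobenzofuran-5-carboxylate
Product: 10 methyl (2R,3S)-3-[(tert-butyldimethylsilyloxy)methyl]-2-[3,5-dimethoxy-4-(triisopropylsilyloxy)phenyl]-7-methoxy-2,3-dihydrobenzofuran-5-carboxylate
Conditions: t-BuMe2SiCl, imidazole, CH2Cl2, 0 °C to rt
Reagents that add atoms: tert-butyldimethylsilyl chloride, CC(C)(C)[Si](C)(C)Cl
Why: Silylation of the only free hydroxyl, so that the hydride reduction and the basic olefination meet no acidic proton; the imidazole-buffered medium leaves the acid-labile C2–O1 bond alone.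

Step 7
Reactants: 10 methyl (2R,3S)-3-[(tert-butyldimethylsilyloxy)methyl]-2-[3,5-dimethoxy-4-(triisopropylsilyloxy)phenyl]-7-methoxy-2,3-dihydrobenzofuran-5-carboxylate
Product: 11 [(2R,3S)-3-[(tert-butyldimethylsilyloxy)methyl]-2-[3,5-dimethoxy-4-(triisopropylsilyloxy)phenyl]-7-methoxy-2,3-dihydrobenzofuran-5-yl]methanol
Conditions: i-Bu2AlH, CH2Cl2, −78 to 0 °C; aq. potassium sodium tartrate
Reagents that add atoms: none
Why: Hydride reduction of the aryl ester to the benzylic alcohol; low temperature and a tartrate work-up avoid Lewis-acid ionisation at C2, and neither silyl ether is attacked.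

Step 8
Reactants: 11 [(2R,3S)-3-[(tert-butyldimethylsilyloxy)methyl]-2-[3,5-dimethoxy-4-(triisopropylsilyloxy)phenyl]-7-methoxy-2,3-dihydrobenzofuran-5-yl]methanol
Product: 12 (2R,3S)-3-[(tert-butyldimethylsilyloxy)methyl]-2-[3,5-dimethoxy-4-(triisopropylsilyloxy)phenyl]-7-methoxy-2,3-dihydrobenzofuran-5-carbaldehyde
Conditions: MnO2 (activated, excess), CH2Cl2, rt
Reagents that add atoms: none
Why: MnO2 oxidises benzylic alcohols selectively to aldehydes under neutral conditions without over-oxidation; the stereocentres are not involved.

Step 9
Reactants: 13 3,5-dihydroxybenzaldehyde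
Product: 14 3,5-bis(triisopropylsilyloxy)benzaldehyde
Conditions: i-Pr3SiCl, imidazole, DMF, rt
Reagents that add atoms: triisopropylsilyl chloride, CC(C)[Si](Cl)(C(C)C)C(C)C
Why: Double silylation of the two phenols; triisopropylsilyl is chosen over smaller silyl groups so that the aryl ethers survive the amide base of step 13.

Step 10
Reactants: 14 3,5-bis(triisopropylsilyloxy)benzaldehyde
Product: 15 [3,5-bis(triisopropylsilyloxy)phenyl]methanol
Conditions: NaBH4, EtOH–THF, 0 °C
Reagents that add atoms: none
Why: Borohydride reduction of an aromatic aldehyde; a short reaction time at 0 °C keeps the aryl silyl ethers intact.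

Step 11
Reactants: 15 [3,5-bis(triisopropylsilyloxy)phenyl]methanol
Product: 16 3,5-bis(triisopropylsilyloxy)benzyl bromide
Conditions: CBr4, PPh3, CH2Cl2, 0 °C
Reagents that add atoms: carbon tetrabromide, BrC(Br)(Br)Br
Why: Appel reaction: the benzylic alcohol is converted into the bromide under neutral conditions by SN2 displacement of the oxyphosphonium group.

Step 12
Reactants: 16 3,5-bis(triisopropylsilyloxy)benzyl bromide
Product: 17 diethyl [3,5-bis(triisopropylsilyloxy)benzyl]phosphonate
Conditions: P(OEt)3 (neat), 130 °C
Reagents that add atoms: triethyl phosphite, CCOP(OCC)OCC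
Why: Michaelis–Arbuzov reaction of a benzylic bromide; bromoethane distils off and drives the reaction to completion.

Step 13
Reactants: 12 (2R,3S)-3-[(tert-butyldimethylsilyloxy)methyl]-2-[3,5-dimethoxy-4-(triisopropylsilyloxy)phenyl]-7-methoxy-2,3-dihydrobenzofuran-5-carbaldehyde; 17 diethyl [3,5-bis(triisopropylsilyloxy)benzyl]phosphonate
Product: 18 (2R,3S)-5-[(E)-2-[3,5-bis(triisopropylsilyloxy)phenyl]vinyl]-3-[(tert-butyldimethylsilyloxy)methyl]-2-[3,5-dimethoxy-4-(triisopropylsilyloxy)phenyl]-7-methoxy-2,3-dihydrobenzofuran
Conditions: 17 (1.3 equiv), KN(SiMe3)2 (1.2 equiv), THF, −78 °C; then 12, −78 °C to rt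
Reagents that add atoms: none
Why: Horner–Wadsworth–Emmons olefination: a semi-stabilised benzylic phosphonate anion and an aromatic aldehyde give the (E)-stilbene through the preferred anti adduct; keeping the base below the amount of phosphonate leaves no free amide that could open the dihydrofuran by elimination across C3–C2.

Step 14
Reactants: 18 (2R,3S)-5-[(E)-2-[3,5-bis(triisopropylsilyloxy)phenyl]vinyl]-3-[(tert-butyldimethylsilyloxy)methyl]-2-[3,5-dimethoxy-4-(triisopropylsilyloxy)phenyl]-7-methoxy-2,3-dihydrobenzofuran
Product: 19 gnetucleistol F, 5-[(E)-2-[(2R,3S)-3-(hydroxymethyl)-2-(4-hydroxy-3,5-dimethoxyphenyl)-7-methoxy-2,3-dihydrobenzofuran-5-yl]vinyl]benzene-1,3-diol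
Conditions: Bu4NF, AcOH, THF, 0 °C to rt, argon, dark
Reagents that add atoms: none
Why: Fluoride cleaves the three aryl and the one alkyl silyl ether in one operation; acetic acid keeps the freed ring B phenol protonated so that it cannot expel O1 as a para-quinone methide, which leaves C2 and C3 as set, and exclusion of light and air protects the hydroxystilbene.

## Compound list

1 | syringaldehyde (4-hydroxy-3,5-dimethoxybenzaldehyde) | COc1cc(C=O)cc(OC)c1O | starting material
2 | 3,5-dimethoxy-4-(triisopropylsilyloxy)benzaldehyde | COc1cc(C=O)cc(OC)c1O[Si](C(C)C)(C(C)C)C(C)C | intermediate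
3 | 3,5-dimethoxy-4-(triisopropylsilyloxy)styrene | COc1cc(C=C)cc(OC)c1O[Si](C(C)C)(C(C)C)C(C)C | intermediate
4 | methyl vanillate (methyl 4-hydroxy-3-methoxybenzoate) | COC(=O)c1ccc(O)c(OC)c1 | starting material
5 | methyl 4-hydroxy-3-iodo-5-methoxybenzoate | COC(=O)c1cc(I)c(O)c(OC)c1 | intermediate
6 | methyl 4-hydroxy-3-methoxy-5-[(E)-2-[3,5-dimethoxy-4-(triisopropylsilyloxy)phenyl]vinyl]benzoate | COc1cc(/C=C/c2cc(C(=O)OC)cc(OC)c2O)cc(OC)c1O[Si](C(C)C)(C(C)C)C(C)C | intermediate
7 | formaldehyde (used as paraformaldehyde) | C=O | starting material
8 | open-chain benzylic cation: 3-hydroxy-2-[2-hydroxy-3-methoxy-5-(methoxycarbonyl)phenyl]-1-[3,5-dimethoxy-4-(triisopropylsilyloxy)phenyl]propan-1-ylium, the carbon next to the cationic centre having the configuration it keeps as C3 of 9; ion pair with the catalyst anion | COc1cc([CH+][C@H](CO)c2cc(C(=O)OC)cc(OC)c2O)cc(OC)c1O[Si](C(C)C)(C(C)C)C(C)C | intermediate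
9 | methyl (2R,3S)-2-[3,5-dimethoxy-4-(triisopropylsilyloxy)phenyl]-3-(hydroxymethyl)-7-methoxy-2,3-dihydrobenzofuran-5-carboxylate (trans) | COc1cc([C@@H]2Oc3c(OC)cc(C(=O)OC)cc3[C@H]2CO)cc(OC)c1O[Si](C(C)C)(C(C)C)C(C)C | intermediate
10 | methyl (2R,3S)-3-[(tert-butyldimethylsilyloxy)methyl]-2-[3,5-dimethoxy-4-(triisopropylsilyloxy)phenyl]-7-methoxy-2,3-dihydrobenzofuran-5-carboxylate | COc1cc([C@@H]2Oc3c(OC)cc(C(=O)OC)cc3[C@H]2CO[Si](C)(C)C(C)(C)C)cc(OC)c1O[Si](C(C)C)(C(C)C)C(C)C | intermediate
11 | [(2R,3S)-3-[(tert-butyldimethylsilyloxy)methyl]-2-[3,5-dimethoxy-4-(triisopropylsilyloxy)phenyl]-7-methoxy-2,3-dihydrobenzofuran-5-yl]methanol | COc1cc([C@@H]2Oc3c(OC)cc(CO)cc3[C@H]2CO[Si](C)(C)C(C)(C)C)cc(OC)c1O[Si](C(C)C)(C(C)C)C(C)C | intermediate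
12 | (2R,3S)-3-[(tert-butyldimethylsilyloxy)methyl]-2-[3,5-dimethoxy-4-(triisopropylsilyloxy)phenyl]-7-methoxy-2,3-dihydrobenzofuran-5-carbaldehyde | COc1cc([C@@H]2Oc3c(OC)cc(C=O)cc3[C@H]2CO[Si](C)(C)C(C)(C)C)cc(OC)c1O[Si](C(C)C)(C(C)C)C(C)C | intermediate
13 | 3,5-dihydroxybenzaldehyde | O=Cc1cc(O)cc(O)c1 | starting material
14 | 3,5-bis(triisopropylsilyloxy)benzaldehyde | O=Cc1cc(O[Si](C(C)C)(C(C)C)C(C)C)cc(O[Si](C(C)C)(C(C)C)C(C)C)c1 | intermediate
15 | [3,5-bis(triisopropylsilyloxy)phenyl]methanol | OCc1cc(O[Si](C(C)C)(C(C)C)C(C)C)cc(O[Si](C(C)C)(C(C)C)C(C)C)c1 | intermediate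
16 | 3,5-bis(triisopropylsilyloxy)benzyl bromide | BrCc1cc(O[Si](C(C)C)(C(C)C)C(C)C)cc(O[Si](C(C)C)(C(C)C)C(C)C)c1 | intermediate
17 | diethyl [3,5-bis(triisopropylsilyloxy)benzyl]phosphonate | CCOP(=O)(Cc1cc(O[Si](C(C)C)(C(C)C)C(C)C)cc(O[Si](C(C)C)(C(C)C)C(C)C)c1)OCC | intermediate
18 | (2R,3S)-5-[(E)-2-[3,5-bis(triisopropylsilyloxy)phenyl]vinyl]-3-[(tert-butyldimethylsilyloxy)methyl]-2-[3,5-dimethoxy-4-(triisopropylsilyloxy)phenyl]-7-methoxy-2,3-dihydrobenzofuran | COc1cc([C@@H]2Oc3c(OC)cc(/C=C/c4cc(O[Si](C(C)C)(C(C)C)C(C)C)cc(O[Si](C(C)C)(C(C)C)C(C)C)c4)cc3[C@H]2CO[Si](C)(C)C(C)(C)C)cc(OC)c1O[Si](C(C)C)(C(C)C)C(C)C | intermediate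
19 | gnetucleistol F, 5-[(E)-2-[(2R,3S)-3-(hydroxymethyl)-2-(4-hydroxy-3,5-dimethoxyphenyl)-7-methoxy-2,3-dihydrobenzofuran-5-yl]vinyl]benzene-1,3-diol | COc1cc([C@@H]2Oc3c(OC)cc(/C=C/c4cc(O)cc(O)c4)cc3[C@H]2CO)cc(OC)c1O | target

## Step count and least certain steps

Total: 14 steps. Longest linear sequence: 9 steps (steps 1, 2, 4, 5, 6, 7, 8, 13, 14, from syringaldehyde 1). The phosphonate branch (steps 9 to 12) and the iodide (step 3) join it.

**Step 5 (key step, proposed new method).**
- Most likely failure: misdirected regiochemistry of the first C–C bond. Formaldehyde could attack at C2 and leave the charge next to ring A, from where no ring closure is possible. The reason is that a silyloxy group twisted out of plane by two ortho methoxy groups is a weaker donor than an unhindered para oxygen, so the two benzylic positions may be closer in cation-stabilising ability than the design assumes.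
- Further possible failures: protonation of the stilbene by the strong acid (hydroalkoxylation without formaldehyde, or dimerisation); O-hydroxymethylation of the ring A phenol followed by an internal Prins closure to ring isomers; and weak facial discrimination, because the catalyst class was developed for terminal styrenes.
- A change that stays inside the strategy is a stronger donor on the para oxygen of ring B.
- Fallback with known chemistry (sets out from iodide 5 and aldehyde 2, comes back at 9): C3 is set by an auxiliary aldol reaction and the ring is closed by the same cation capture, starting from a carbinol. Benzylation of 5 (BnBr, K2CO3, DMF) gives methyl 4-(benzyloxy)-3-iodo-5-methoxybenzoate F1. Palladium-catalysed coupling with the Reformatsky reagent BrZnCH2CO2t-Bu (Pd2(dba)3, XPhos, THF, 60 °C) gives methyl 4-(benzyloxy)-3-(2-tert-butoxy-2-oxoethyl)-5-methoxybenzoate F2. CF3CO2H in CH2Cl2 cleaves the tert-butyl ester to [2-(benzyloxy)-3-methoxy-5-(methoxycarbonyl)phenyl]acetic acid F3. Activation as the pivalic mixed anhydride and reaction with lithiated (R)-4-benzyl-2-oxazolidinone gives (R)-4-benzyl-3-{[2-(benzyloxy)-3-methoxy-5-(methoxycarbonyl)phenyl]acetyl}oxazolidin-2-one F4. An Evans syn-aldol reaction with 2 (Bu2BOTf, i-Pr2NEt, CH2Cl2, −78 to 0 °C) gives (R)-4-benzyl-3-{(2R,3R)-2-[2-(benzyloxy)-3-methoxy-5-(methoxycarbonyl)phenyl]-3-[3,5-dimethoxy-4-(triisopropylsilyloxy)phenyl]-3-hydroxypropanoyl}oxazolidin-2-one F5, whose alpha carbon becomes C3. LiBH4 (THF, a little MeOH, 0 °C) removes the auxiliary reductively, the aryl ester being slower to react, and gives methyl 4-(benzyloxy)-3-{(1R,2S)-1,3-dihydroxy-1-[3,5-dimethoxy-4-(triisopropylsilyloxy)phenyl]propan-2-yl}-5-methoxybenzoate F6. Hydrogenolysis (H2, palladium on carbon, EtOAc) frees the phenol and gives methyl 3-{(1R,2S)-1,3-dihydroxy-1-[3,5-dimethoxy-4-(triisopropylsilyloxy)phenyl]propan-2-yl}-4-hydroxy-5-methoxybenzoate F7. Catalytic TsOH in CH2Cl2 then ionises the benzylic carbinol and the phenol closes the ring to trans 9. This replaces steps 3 to 5 by eight operations but uses only established reactions.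

**Step 4 (Heck coupling).**
- Most likely failure: slow or incomplete coupling through catalyst deactivation. Under the amine base the ortho-iodophenol is partly present as phenoxide, which slows oxidative addition and can bind palladium. The electron-rich styrene 3 may also polymerise or be arylated at its internal carbon at 90 °C.
- Fallback (sets out from 3 and 5, comes back at 6): cross-metathesis of 3 with vinylboronic acid pinacol ester (second-generation Grubbs catalyst, CH2Cl2, 40 °C) gives 2-[(E)-2-[3,5-dimethoxy-4-(triisopropylsilyloxy)phenyl]vinyl]-4,4,5,5-tetramethyl-1,3,2-dioxaborolane F8. Suzuki–Miyaura coupling of F8 with 5 (Pd(dppf)Cl2, K3PO4, dioxane–water, 80 °C), a reaction type that tolerates free ortho-halophenols, gives 6.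

**Step 13 (olefination).**
- Most likely failure: base-induced opening of the dihydrofuran, by removal of the benzylic C3 proton with expulsion of O1. O1 is a good leaving group here because the aldehyde is para to it. Partial loss of aryl silyl groups is also possible if free strong base is present.
- Fallback (sets out from 12, comes back at 18): the C=C bond is made by palladium catalysis under a weak amine base. Wittig methylenation of 12 (Ph3PCH3Br, NaN(SiMe3)2, THF, −78 to 0 °C; a much weaker base than the phosphonate anion) gives (2R,3S)-3-[(tert-butyldimethylsilyloxy)methyl]-2-[3,5-dimethoxy-4-(triisopropylsilyloxy)phenyl]-7-methoxy-5-vinyl-2,3-dihydrobenzofuran F9. Heck coupling of F9 (Pd(OAc)2, P(o-tol)3, Et3N, DMF, 90 °C) with 1-bromo-3,5-bis(triisopropylsilyloxy)benzene F10, made from commercial 5-bromoresorcinol with i-Pr3SiCl and imidazole, gives 18.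

## Further compounds

F1 | step 5 | methyl 4-(benzyloxy)-3-iodo-5-methoxybenzoate | COC(=O)c1cc(I)c(OCc2ccccc2)c(OC)c1
F2 | step 5 | methyl 4-(benzyloxy)-3-(2-tert-butoxy-2-oxoethyl)-5-methoxybenzoate | COC(=O)c1cc(CC(=O)OC(C)(C)C)c(OCc2ccccc2)c(OC)c1
F3 | step 5 | [2-(benzyloxy)-3-methoxy-5-(methoxycarbonyl)phenyl]acetic acid | COC(=O)c1cc(CC(=O)O)c(OCc2ccccc2)c(OC)c1
F4 | step 5 | (R)-4-benzyl-3-{[2-(benzyloxy)-3-methoxy-5-(methoxycarbonyl)phenyl]acetyl}oxazolidin-2-one | O=C1OC[C@@H](Cc2ccccc2)N1C(=O)Cc1cc(C(=O)OC)cc(OC)c1OCc1ccccc1
F5 | step 5 | (R)-4-benzyl-3-{(2R,3R)-2-[2-(benzyloxy)-3-methoxy-5-(methoxycarbonyl)phenyl]-3-[3,5-dimethoxy-4-(triisopropylsilyloxy)phenyl]-3-hydroxypropanoyl}oxazolidin-2-one | O=C1OC[C@@H](Cc2ccccc2)N1C(=O)[C@@H]([C@@H](O)c1cc(OC)c(O[Si](C(C)C)(C(C)C)C(C)C)c(OC)c1)c1cc(C(=O)OC)cc(OC)c1OCc1ccccc1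
F6 | step 5 | methyl 4-(benzyloxy)-3-{(1R,2S)-1,3-dihydroxy-1-[3,5-dimethoxy-4-(triisopropylsilyloxy)phenyl]propan-2-yl}-5-methoxybenzoate | OC[C@@H]([C@@H](O)c1cc(OC)c(O[Si](C(C)C)(C(C)C)C(C)C)c(OC)c1)c1cc(C(=O)OC)cc(OC)c1OCc1ccccc1
F7 | step 5 | methyl 3-{(1R,2S)-1,3-dihydroxy-1-[3,5-dimethoxy-4-(triisopropylsilyloxy)phenyl]propan-2-yl}-4-hydroxy-5-methoxybenzoate | OC[C@@H]([C@@H](O)c1cc(OC)c(O[Si](C(C)C)(C(C)C)C(C)C)c(OC)c1)c1cc(C(=O)OC)cc(OC)c1O
F8 | step 4 | 2-[(E)-2-[3,5-dimethoxy-4-(triisopropylsilyloxy)phenyl]vinyl]-4,4,5,5-tetramethyl-1,3,2-dioxaborolane | COc1cc(/C=C/B2OC(C)(C)C(C)(C)O2)cc(OC)c1O[Si](C(C)C)(C(C)C)C(C)C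
F9 | step 13 | (2R,3S)-3-[(tert-butyldimethylsilyloxy)methyl]-2-[3,5-dimethoxy-4-(triisopropylsilyloxy)phenyl]-7-methoxy-5-vinyl-2,3-dihydrobenzofuran | COc1cc([C@@H]2Oc3c(OC)cc(C=C)cc3[C@H]2CO[Si](C)(C)C(C)(C)C)cc(OC)c1O[Si](C(C)C)(C(C)C)C(C)C
F10 | step 13 | 1-bromo-3,5-bis(triisopropylsilyloxy)benzene | Brc1cc(O[Si](C(C)C)(C(C)C)C(C)C)cc(O[Si](C(C)C)(C(C)C)C(C)C)c1
A1 | alternative 1 | (2R,3S)-3-[(tert-butyldimethylsilyloxy)methyl]-2-[3,5-dimethoxy-4-(methoxymethoxy)phenyl]-7-methoxy-2,3-dihydrobenzofuran (trans) | COCOc1c(OC)cc([C@@H]2Oc3c(OC)cccc3[C@H]2CO[Si](C)(C)C(C)(C)C)cc1OC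
A2 | alternative 1 | (1R,2S)-2-(2-bromo-3-methoxyphenyl)-3-(tert-butyldimethylsilyloxy)-1-[3,5-dimethoxy-4-(methoxymethoxy)phenyl]propan-1-ol | COCOc1c(OC)cc([C@H](O)[C@H](CO[Si](C)(C)C(C)(C)C)c2cccc(OC)c2Br)cc1OC
A3 | alternative 2 | methyl (2R,3R)-5-bromo-2-[3,5-dimethoxy-4-(pivaloyloxy)phenyl]-7-methoxy-2,3-dihydrobenzofuran-3-carboxylate (trans) | COc1cc([C@@H]2Oc3c(OC)cc(Br)cc3[C@H]2C(=O)OC)cc(OC)c1OC(=O)C(C)(C)C
A4 | alternative 2 | (2R)-6-bromo-2-[3,5-dimethoxy-4-(pivaloyloxy)phenyl]-8-methoxychroman-4-one | O=C1C[C@H](c2cc(OC)c(OC(=O)C(C)(C)C)c(OC)c2)Oc2c(OC)cc(Br)cc12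
A5 | alternative 3 | (2R,3S)-5-bromo-2-(4-hydroxy-3,5-dimethoxyphenyl)-3-(hydroxymethyl)-7-methoxy-2,3-dihydrobenzofuran (trans) | COc1cc([C@@H]2Oc3c(OC)cc(Br)cc3[C@H]2CO)cc(OC)c1O
A6 | alternative 3 | (2S)-2-(5-bromo-2-hydroxy-3-methoxyphenyl)-1-(4-hydroxy-3,5-dimethoxyphenyl)propane-1,3-diol (either configuration at C1) | COc1cc(C(O)[C@H](CO)c2cc(Br)cc(OC)c2O)cc(OC)c1O
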